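Retrosynthesis: after the four O-benzyl groups are removed, the only cut between the two halves is the ether bond from C8 of flavone II to O4' of flavone I. Flavone I is then cut at O1–C2 (ring closure) and C2–C3 (aldol), back to phloroacetophenone and MOM-protected 4-hydroxybenzaldehyde. Flavone II is apigenin itself.
Enabling feature: C8 of flavone II is a free A-ring CH. It is para to the 5-OH that is hydrogen-bonded to the C4 carbonyl, and it lies between O7 and the pyranone O1. Oxidation of this phenol makes C8 electrophilic, and the 4'-OH of flavone I sits on a B ring made electron-poor by the para chromone, so it can react through oxygen.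
Forward: the acetophenone and the aldehyde give a chalcone, oxidative cyclisation closes the pyranone ring of flavone I, and the 4'-OH is freed. Apigenin is benzylated at O7 and O4'. The two complete flavones are joined by anodic C8–H/O–H coupling, and hydrogenolysis follows.
Stereochemistry: nothing has to be set. The E alkene of the chalcone and the sp3 C8 of the transient dienone both disappear along the way.

Key step: step 6

Assumption: the target has no stereocentre and its diaryl ether rotates freely, so it is achiral and the constitution alone defines the compound asked for.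

Step 1
Reactants: 1 2',4',6'-trihydroxyacetophenone (phloroacetophenone)
Product: 2 4',6'-bis(benzyloxy)-2'-hydroxyacetophenone
Conditions: BnBr (2.1 equiv), K2CO3, DMF, rt
Reagents that add atoms: benzyl bromide, BrCc1ccccc1
Why: Williamson ether synthesis; the para OH and one of the two equivalent ortho OH groups are alkylated, after which the last OH is locked in a hydrogen bond to the acetyl oxygen and should not react with the limited amount of halide under carbonate.

Step 2
Reactants: 2 4',6'-bis(benzyloxy)-2'-hydroxyacetophenone; 3 4-(methoxymethoxy)benzaldehyde
Product: 4 (E)-1-[2,4-bis(benzyloxy)-6-hydroxyphenyl]-3-[4-(methoxymethoxy)phenyl]prop-2-en-1-one (2'-hydroxychalcone)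
Conditions: KOH (50 % aq), EtOH–THF, rt
Reagents that add atoms: none
Why: Claisen–Schmidt condensation; only the methyl ketone can enolise, E1cB loss of water gives the conjugated E enone, and benzyl and MOM ethers are inert to hydroxide.

Step 3
Reactants: 4 2'-hydroxychalcone
Product: 5 5,7-bis(benzyloxy)-4'-(methoxymethoxy)flavone
Conditions: I2 (10 mol %), DMSO, 120 °C
Reagents that add atoms: none
Why: Iodine-catalysed oxidative cyclisation of a 2'-hydroxychalcone (6-endo O1–C2 closure and dehydrogenation, DMSO as terminal oxidant); the low iodine loading limits ring iodination and acid build-up, and partial loss of the MOM group would be harmless because the next step removes it.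

Step 4
Reactants: 5 5,7-bis(benzyloxy)-4'-(methoxymethoxy)flavone
Product: 6 5,7-di-O-benzylapigenin (5,7-bis(benzyloxy)-4'-hydroxyflavone)
Conditions: 3 M aq HCl–THF (1:3), 45 °C
Reagents that add atoms: none
Why: Acid-catalysed acetal hydrolysis; the MOM acetal ionises in dilute acid much faster than an aryl benzyl ether is cleaved, and the mild temperature should spare the peri 5-O-benzyl group.

Step 5
Reactants: 7 apigenin (5,7,4'-trihydroxyflavone)
Product: 8 7,4'-di-O-benzylapigenin (7,4'-bis(benzyloxy)-5-hydroxyflavone)
Conditions: BnBr (2.1 equiv), K2CO3, DMF, rt to 40 °C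
Reagents that add atoms: benzyl bromide, BrCc1ccccc1
Why: Williamson ether synthesis; the 7-OH and 4'-OH are acidic vinylogous acids and are alkylated, whereas the 5-OH chelated to C4=O should stay free with two equivalents of halide.

Step 6
Reactants: 6 5,7-di-O-benzylapigenin; 8 7,4'-di-O-benzylapigenin
Product: 10 7,4'-di-O-benzyl-8-[4-(5,7-dibenzyloxy-4-oxo-4H-chromen-2-yl)phenoxy]apigenin (tetra-O-benzyl-lanaroflavone), via 8-aryloxydienone 9 (not isolated)
Conditions: 6 (3 equiv), 8 (1 equiv), glassy carbon anode, Pt cathode, undivided cell, Bu4NPF6 (0.1 M), dry HFIP–CH2Cl2 (4:1), no added base, anode held at the foot of the first wave of 8, ca. 1 F per mol of 8, 20 °C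
Reagents that add atoms: none
Why: Proposed new method: at the anode the A ring of 8 should lose one electron while the 5-OH proton moves along its hydrogen bond to the basic γ-pyrone oxygen, the resulting electrophilic phenoxyl radical cation has its largest coefficient at C8 (para to O5), the un-ionised 4'-OH of 6 adds there through oxygen, loss of a second electron and a proton gives the 8-aryloxy-8H-dienone 9, and enolisation of 9 restores the aromatic ring in 10 while the two protons are discharged as H2 at the cathode. The closest known reaction types are the Elbs persulfate oxidation of 5-hydroxyflavones (new C8–O bond para to the 5-OH), anodic dehydrogenative phenol–arene cross-coupling in HFIP (C–C bonds only), the anodic oxidation of 2,6-dihalophenols to 4-aryloxydienones that are carried on to diaryl ethers, and the copper–amine oxidative polymerisation of 2,6-dimethylphenol, which joins a phenol oxygen to a para C–H; none of them has joined two flavones through C8–O. No ring closes and no stereocentre remains, because the sp3 C8 of 9 becomes planar again on enolisation. The step needs oxidation of 8 before 6, attack at C8 and not at C6, and reaction of 6 through oxygen and not through C3' or its own C6/C8. The first should follow from the built-in proton relay of 8, the push–pull deactivation of the 4'-phenol of 6 by its para chromone, HFIP binding to that exposed oxygen, the absence of base and the lack of any free A-ring OH in 6, the second from the para preference that the Elbs oxidation shows on this same ring, and the third from crowding, since C8 lies between O1 and the 7-benzyloxy group, so an oxygen atom fits where a C–C bond would create a tri- or tetra-ortho-substituted biaryl. O7 and O1 are meta to O5 and cannot stabilise a free phenoxonium ion, so capture is placed at the radical-cation stage, and because 10 as a 4-aryloxyphenol is oxidised more easily than 8, the potential is kept low, 6 is used in excess and the electrolysis is stopped near half conversion with recovery of both flavones.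

Step 7
Reactants: 10 tetra-O-benzyl-lanaroflavone
Product: 11 lanaroflavone (4'-O-8''-biapigenin)
Conditions: H2 (1 atm), 10 % Pd/C, THF–MeOH (1:1), rt
Reagents that add atoms: none
Why: Catalytic hydrogenolysis of aryl benzyl ethers; the medium is neutral and cold, so the pyranone ring is never opened and a Wessely–Moser shift of the ether from C8 to C6 cannot occur, and the diaryl ether and the chromone double bonds should survive at one atmosphere.

Compound list
1 | 2',4',6'-trihydroxyacetophenone | CC(=O)c1c(O)cc(O)cc1O | starting material
2 | 4',6'-bis(benzyloxy)-2'-hydroxyacetophenone | CC(=O)c1c(O)cc(OCc2ccccc2)cc1OCc1ccccc1 | intermediate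
3 | 4-(methoxymethoxy)benzaldehyde | COCOc1ccc(C=O)cc1 | starting material
4 | (E)-4',6'-bis(benzyloxy)-2'-hydroxy-4-(methoxymethoxy)chalcone | O=C(/C=C/c1ccc(OCOC)cc1)c1c(O)cc(OCc2ccccc2)cc1OCc1ccccc1 | intermediate
5 | 5,7-bis(benzyloxy)-4'-(methoxymethoxy)flavone | COCOc1ccc(cc1)-c1cc(=O)c2c(OCc3ccccc3)cc(OCc3ccccc3)cc2o1 | intermediate
6 | 5,7-di-O-benzylapigenin (free 4'-OH) | O=c1cc(-c2ccc(O)cc2)oc2cc(OCc3ccccc3)cc(OCc3ccccc3)c12 | intermediate
7 | apigenin | O=c1cc(-c2ccc(O)cc2)oc2cc(O)cc(O)c12 | starting material
8 | 7,4'-di-O-benzylapigenin (free chelated 5-OH) | O=c1cc(-c2ccc(OCc3ccccc3)cc2)oc2cc(OCc3ccccc3)cc(O)c12 | intermediate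
9 | 8-aryloxy-8H-chromene-4,5-dione tautomer of 10 (racemic at C8, transient) | O=C1C=C(OCc2ccccc2)C(Oc2ccc(cc2)-c2cc(=O)c3c(OCc4ccccc4)cc(OCc4ccccc4)cc3o2)C2=C1C(=O)C=C(c1ccc(OCc3ccccc3)cc1)O2 | intermediate
10 | tetra-O-benzyl-lanaroflavone (free 5''-OH) | O=c1cc(-c2ccc(Oc3c(OCc4ccccc4)cc(O)c4c(=O)cc(-c5ccc(OCc6ccccc6)cc5)oc34)cc2)oc2cc(OCc3ccccc3)cc(OCc3ccccc3)c12 | intermediate
11 | lanaroflavone | O=c1cc(-c2ccc(Oc3c(O)cc(O)c4c(=O)cc(-c5ccc(O)cc5)oc34)cc2)oc2cc(O)cc(O)c12 | target

Total step count: 7. Longest linear sequence: 6 (steps 1, 2, 3, 4, 6, 7).

Steps most likely to fail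

Risk 1, step 6.
- The oxidation potentials of the two partners are expected to lie close together. The order of oxidation may therefore invert, and the 4'-phenol of 6 would then be oxidised first and couple through C3' or with itself.
- The product may be oxidised further as it forms.
- Benzyl groups may be lost oxidatively from the radical cation.
- Part of the attack may go to C6.
- The fallback replaces the C–H coupling by a prefunctionalised Ullmann ether synthesis. It sets out from 8, with 6 as the phenol partner.
- The chelated 5-OH of 8 is benzylated under forcing conditions (BnBr, K2CO3, DMF, 80 °C) to give 5,7,4'-tri-O-benzylapigenin F1.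
- Electrophilic iodination (NIS, cat. TFA, MeCN–CH2Cl2), which in fully alkylated 5,7-dioxygenated flavones goes to C8, gives 8-iodo-5,7,4'-tri-O-benzylapigenin F2.
- Copper-catalysed coupling of F2 with 6 (CuI, picolinic acid, K3PO4, DMSO, 90 °C, a ligand system suited to hindered partners) gives penta-O-benzyl-lanaroflavone F3.
- F3 is hydrogenolysed under the conditions of step 7, so the fallback returns to the route at 11.

Risk 2, step 3.
- Hydrogen iodide formed at 120 °C may strip the peri 5-O-benzyl group.
- Electrophilic iodine may substitute the electron-rich A ring.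
- The fallback avoids iodine and acid. It sets out from 4.
- Oxa-Michael closure (NaOAc, EtOH, reflux) gives racemic 5,7-bis(benzyloxy)-4'-(methoxymethoxy)flavanone F4.
- Dehydrogenation of F4 with DDQ in refluxing dioxane returns to the route at 5.

Risk 3, step 7.
- The hydrogenolysis may stall when partly debenzylated, poorly soluble intermediates settle on the catalyst.
- Prolonged exposure may begin to saturate a C2–C3 double bond.
- The fallback changes from reductive to Lewis-acid cleavage. It sets out from 10 and reaches 11 directly with BCl3 and pentamethylbenzene as cation scavenger in CH2Cl2 at −78 °C, followed by a methanol quench. The temperature is far below that needed for Wessely–Moser isomerisation, and no new compound arises (F0).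

Further compounds
F1 | step 6 | 5,7,4'-tri-O-benzylapigenin | O=c1cc(-c2ccc(OCc3ccccc3)cc2)oc2cc(OCc3ccccc3)cc(OCc3ccccc3)c12
F2 | step 6 | 8-iodo-5,7,4'-tri-O-benzylapigenin | O=c1cc(-c2ccc(OCc3ccccc3)cc2)oc2c(I)c(OCc3ccccc3)cc(OCc3ccccc3)c12
F3 | step 6 | penta-O-benzyl-lanaroflavone | O=c1cc(-c2ccc(Oc3c(OCc4ccccc4)cc(OCc4ccccc4)c4c(=O)cc(-c5ccc(OCc6ccccc6)cc5)oc34)cc2)oc2cc(OCc3ccccc3)cc(OCc3ccccc3)c12
F4 | step 3 | racemic 5,7-bis(benzyloxy)-4'-(methoxymethoxy)flavanone | COCOc1ccc(cc1)C1CC(=O)c2c(OCc3ccccc3)cc(OCc3ccccc3)cc2O1
F0 | step 7 | none | none
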